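**Remark (assumptions on the chemistry).** Unit 1 is the flavanone half that carries the aryl group at C3 (eriodictyol type), and unit 2 is the flavanonol half (taxifolin type). Atom numbers are the usual flavonoid numbers within each unit. DBB stands for 3,4-bis(benzyloxy)benzyl. The racemate 5 is written as the pair of its two enantiomers. Compounds 2 and 10 are taken as commercially available. Step 1 incorporates three equivalents of 2; the second and third are entered on its reagent line.

## Retrosynthetic overview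

1. Manniflavanone ⇐ global hydrogenolysis of 14 ⇐ C3(unit 1)–C8(unit 2) bond, made by photoredox radical arylation that joins bromoflavanone 13 to flavanonol 6.
2. Ring C of unit 2 is closed by forming its C2–C3 bond in a Norrish–Yang-type photocyclisation of aryl glyoxal 4. Compound 4 comes in two steps from phloroacetophenone and three equivalents of a benzylic chloride that serves both as protecting group and as the future C2 and ring B. The racemic product is then resolved.
3. Enabling feature: in ring C of unit 2 the C3–OH/C4=O α-ketol is the footprint of a 1,2-dicarbonyl (ketone C4 on ring A, aldehyde C3). C2–H, flanked by O1 and the catechol ring B, is a weak benzylic ether C–H that lies 1,7 to the aldehyde oxygen. The threefold O-substitution of ring A makes both ortho ethers equivalent.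
4. Ring C of unit 1 is built as a chromone from phloroacetophenone. C2 is then set by rhodium-catalysed asymmetric 1,4-arylation, and C3 is set trans in the union.
5. Ring order: rings A and B are bought; ring C of unit 2 by photocyclisation; ring C of unit 1 by chromone annulation; the bond between the units last.

Key step: step 3

## Route

Step 1
Reactants: 1 1-(2,4,6-trihydroxyphenyl)ethanone; 2 3,4-bis(benzyloxy)benzyl chloride
Product: 3 1-[2,4,6-tris(DBB-oxy)phenyl]ethanone
Conditions: 2 (3.3 equiv in all), K2CO3 (4 equiv), NaI (cat.), DMF, 70 °C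
Reagents that add atoms: 3,4-bis(benzyloxy)benzyl chloride (second equivalent of 2), ClCc1ccc(OCc2ccccc2)c(OCc2ccccc2)c1; 3,4-bis(benzyloxy)benzyl chloride (third equivalent of 2), ClCc1ccc(OCc2ccccc2)c(OCc2ccccc2)c1
Why: Threefold Williamson etherification in which each of the three phenols takes up one molecule of 2, the forcing conditions (DMF, iodide catalysis, excess chloride) also alkylating the two hydrogen-bonded ortho hydroxyls, so that a symmetric triether with two equivalent ortho ethers results; no stereocentre is formed.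

Step 2
Reactants: 3 1-[2,4,6-tris(DBB-oxy)phenyl]ethanone
Product: 4 2-oxo-2-[2,4,6-tris(DBB-oxy)phenyl]acetaldehyde
Conditions: SeO2, 1,4-dioxane/H2O, 90 °C; then azeotropic drying (toluene)
Reagents that add atoms: selenium dioxide, O=[Se]=O
Why: Riley oxidation of an aryl methyl ketone to the aryl glyoxal, the methyl group being the only enolisable position; no stereocentre is formed.

Step 3
Reactants: 4 2-oxo-2-[2,4,6-tris(DBB-oxy)phenyl]acetaldehyde
Product: 5 (±)-trans-2-[3,4-bis(benzyloxy)phenyl]-5,7-bis(DBB-oxy)-3-hydroxychroman-4-one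
Conditions: hν (450 nm LEDs), degassed benzene (5 mM), 20 °C; then NaOAc, EtOH/THF, 40 °C
Reagents that add atoms: none
Why: Proposed new method: visible-light n→π* excitation of the 1,2-dicarbonyl of 4 and intersystem crossing should give a triplet in which the aldehyde oxygen abstracts a benzylic hydrogen of an ortho OCH2Ar group through an eight-membered transition state (1,7-hydrogen transfer), and the resulting 1,6-biradical (hydroxy-substituted α-keto radical at C3, α-aryloxybenzyl radical at C2) should collapse after spin inversion to the C2–C3 bond. The closest known reaction type is the Norrish–Yang photocyclisation of ortho-substituted aryl 1,2-diones through hydrogen abstraction by the remote carbonyl oxygen and of ortho-benzyloxyaryl ketones and glyoxylates to 3-hydroxy-2,3-dihydrobenzofurans; the extension to an aryl glyoxal on a 2,4,6-trioxygenated ring is the new element. Ring C closes as a six-membered ring by combination of the two radical ends of the 1,6-biradical, not by a polar cyclisation. C2 and C3 are created together: the trans relation should follow from a chair-like collapse with aryl and hydroxyl pseudo-equatorial and is secured afterwards because C3, being α to the ketone, equilibrates to the more stable trans isomer under the acetate treatment, whereas the absolute configuration is not set here (racemate) and is fixed in step 4. The step needs site selectivity of hydrogen abstraction, secured by the symmetry of ring A (both ortho ethers are equivalent, and the para ether and the benzyl CH2 groups on the catechols are out of reach), and freedom from secondary photochemistry, secured because only the glyoxal absorbs at 450 nm and the product aryl ketone is transparent there.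

Step 4
Reactants: 5 (±)-trans-2-[3,4-bis(benzyloxy)phenyl]-5,7-bis(DBB-oxy)-3-hydroxychroman-4-one
Product: 6 (2R,3R)-2-[3,4-bis(benzyloxy)phenyl]-5,7-bis(DBB-oxy)-3-hydroxychroman-4-one
Conditions: isobutyric anhydride (0.6 equiv), HyperBTM (2 mol %, antipode chosen on the racemate), i-Pr2NEt, CHCl3, 0 °C, to a little over half conversion; chromatography
Reagents that add atoms: none
Why: Acylative kinetic resolution of a secondary alcohol by a chiral isothiourea acyl-transfer catalyst that recognises the carbonyl π-system next to the carbinol, so that the (2S,3S) alcohol should be acylated faster and the (2R,3R) alcohol recovered, which fixes the absolute configuration at C2 and C3 of unit 2.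

Step 5
Reactants: 1 1-(2,4,6-trihydroxyphenyl)ethanone
Product: 7 1-[2,4-bis(benzyloxy)-6-hydroxyphenyl]ethanone
Conditions: BnBr (2.1 equiv), K2CO3, acetone, reflux
Reagents that add atoms: benzyl bromide, BrCc1ccccc1
Why: Williamson etherification in which the para hydroxyl and one ortho hydroxyl react while the second ortho hydroxyl stays free because it is hydrogen-bonded to the ketone; no stereocentre is formed.

Step 6
Reactants: 7 1-[2,4-bis(benzyloxy)-6-hydroxyphenyl]ethanone
Product: 9 5,7-bis(benzyloxy)-4H-chromen-4-one, via enaminone 8 (not isolated)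
Conditions: Me2NCH(OMe)2, toluene, 95 °C; then conc. HCl, CH2Cl2, 20 °C
Reagents that add atoms: N,N-dimethylformamide dimethyl acetal, COC(OC)N(C)C
Why: Chromone annulation by enaminone formation at the methyl ketone followed by acid-promoted addition of the phenol and loss of dimethylamine; no stereocentre is formed.

Step 7
Reactants: 9 5,7-bis(benzyloxy)-4H-chromen-4-one; 10 [3,4-bis(benzyloxy)phenyl]boronic acid
Product: 11 (2R)-5,7-bis(benzyloxy)-2-[3,4-bis(benzyloxy)phenyl]chroman-4-one
Conditions: [Rh(OH)(cod)]2 (1.5 mol %), MeO-F12-BIPHEP (3.3 mol %, antipode that delivers 2R), CH2Cl2/H2O, 20 °C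
Reagents that add atoms: none
Why: Rhodium-catalysed asymmetric 1,4-addition of an arylboronic acid (Hayashi–Miyaura reaction) applied to a chromone, in which the aryl–rhodium species adds to C2 from the face dictated by the chiral bisphosphine and the rhodium enolate is protonated by water under neutral conditions that do not open the flavanone, so that C2 is set as R by catalyst control.

Step 8
Reactants: 11 (2R)-5,7-bis(benzyloxy)-2-[3,4-bis(benzyloxy)phenyl]chroman-4-one
Product: 13 (2S,3S)-5,7-bis(benzyloxy)-2-[3,4-bis(benzyloxy)phenyl]-3-bromochroman-4-one, via silyl enol ether 12 (not isolated)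
Conditions: TMSOTf, Et3N, CH2Cl2, 0 °C; then NBS, THF, −78 °C
Reagents that add atoms: N-bromosuccinimide, O=C1CCC(=O)N1Br
Why: Soft enolisation (no free enolate, hence no retro-oxa-Michael opening and no loss of the C2 configuration) followed by electrophilic bromination of the silyl enol ether anti to the C2 aryl group, giving the trans bromide whose C3 configuration is not used later because C3 becomes a radical; the change of the C2 descriptor from R to S is only a priority change caused by bromine.

Step 9
Reactants: 13 (2S,3S)-5,7-bis(benzyloxy)-2-[3,4-bis(benzyloxy)phenyl]-3-bromochroman-4-one; 6 (2R,3R)-2-[3,4-bis(benzyloxy)phenyl]-5,7-bis(DBB-oxy)-3-hydroxychroman-4-one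
Product: 14 (2R,3R)-8-{(2R,3S)-5,7-bis(benzyloxy)-2-[3,4-bis(benzyloxy)phenyl]-4-oxochroman-3-yl}-2-[3,4-bis(benzyloxy)phenyl]-5,7-bis(DBB-oxy)-3-hydroxychroman-4-one
Conditions: fac-Ir(ppy)3 (1 mol %), 2,6-lutidine, MeCN/CH2Cl2, 450 nm LEDs, 20 °C; 13 added slowly to 6 (2 equiv, excess recovered)
Reagents that add atoms: none
Why: Photoredox homolytic aromatic substitution (alkylation of an electron-rich arene by an α-carbonyl radical), in which the excited iridium complex reduces the C–Br bond, the electrophilic α-keto radical at C3 of unit 1 adds to C8 of ring A of 6 (the most electron-rich ring, and less hindered than C6, which lies between two benzylic ethers), and oxidation with loss of a proton rearomatises; C2 of unit 1 is untouched and the new C3 stereocentre is set trans to the C2 aryl group both kinetically (approach anti to the aryl) and thermodynamically (C3–H is epimerisable).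

Step 10
Reactants: 14 (2R,3R)-8-{(2R,3S)-5,7-bis(benzyloxy)-2-[3,4-bis(benzyloxy)phenyl]-4-oxochroman-3-yl}-2-[3,4-bis(benzyloxy)phenyl]-5,7-bis(DBB-oxy)-3-hydroxychroman-4-one
Product: 15 manniflavanone
Conditions: H2 (1 atm), Pd(OH)2/C, THF/MeOH, 20 °C
Reagents that add atoms: none
Why: Hydrogenolysis of benzylic C–O bonds, which should cleave all ten benzyl ethers and the two 3,4-dioxygenated benzyl ethers under mild conditions that leave the aryl ketones, the secondary alcohol and the cyclic C2–O1 ethers of the two flavanone rings intact, so that no stereocentre is touched.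

## Compound list

1 | 1-(2,4,6-trihydroxyphenyl)ethanone | CC(=O)c1c(O)cc(O)cc1O | starting material
2 | 3,4-bis(benzyloxy)benzyl chloride | ClCc1ccc(OCc2ccccc2)c(OCc2ccccc2)c1 | starting material
3 | 1-[2,4,6-tris(DBB-oxy)phenyl]ethanone | CC(=O)c1c(OCc2ccc(OCc3ccccc3)c(OCc3ccccc3)c2)cc(OCc2ccc(OCc3ccccc3)c(OCc3ccccc3)c2)cc1OCc1ccc(OCc2ccccc2)c(OCc2ccccc2)c1 | intermediate
4 | 2-oxo-2-[2,4,6-tris(DBB-oxy)phenyl]acetaldehyde | O=CC(=O)c1c(OCc2ccc(OCc3ccccc3)c(OCc3ccccc3)c2)cc(OCc2ccc(OCc3ccccc3)c(OCc3ccccc3)c2)cc1OCc1ccc(OCc2ccccc2)c(OCc2ccccc2)c1 | intermediate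
5 | (±)-trans-2-[3,4-bis(benzyloxy)phenyl]-5,7-bis(DBB-oxy)-3-hydroxychroman-4-one (racemate; both enantiomers written) | O=C1c2c(OCc3ccc(OCc4ccccc4)c(OCc4ccccc4)c3)cc(OCc3ccc(OCc4ccccc4)c(OCc4ccccc4)c3)cc2O[C@H](c2ccc(OCc3ccccc3)c(OCc3ccccc3)c2)[C@H]1O.O=C1c2c(OCc3ccc(OCc4ccccc4)c(OCc4ccccc4)c3)cc(OCc3ccc(OCc4ccccc4)c(OCc4ccccc4)c3)cc2O[C@@H](c2ccc(OCc3ccccc3)c(OCc3ccccc3)c2)[C@@H]1O | intermediate
6 | (2R,3R)-2-[3,4-bis(benzyloxy)phenyl]-5,7-bis(DBB-oxy)-3-hydroxychroman-4-one | O=C1c2c(OCc3ccc(OCc4ccccc4)c(OCc4ccccc4)c3)cc(OCc3ccc(OCc4ccccc4)c(OCc4ccccc4)c3)cc2O[C@H](c2ccc(OCc3ccccc3)c(OCc3ccccc3)c2)[C@H]1O | intermediate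
7 | 1-[2,4-bis(benzyloxy)-6-hydroxyphenyl]ethanone | CC(=O)c1c(O)cc(OCc2ccccc2)cc1OCc1ccccc1 | intermediate
8 | (E)-1-[2,4-bis(benzyloxy)-6-hydroxyphenyl]-3-(dimethylamino)prop-2-en-1-one | CN(C)/C=C/C(=O)c1c(O)cc(OCc2ccccc2)cc1OCc1ccccc1 | intermediate
9 | 5,7-bis(benzyloxy)-4H-chromen-4-one | O=c1ccoc2cc(OCc3ccccc3)cc(OCc3ccccc3)c12 | intermediate
10 | [3,4-bis(benzyloxy)phenyl]boronic acid | OB(O)c1ccc(OCc2ccccc2)c(OCc2ccccc2)c1 | starting material
11 | (2R)-5,7-bis(benzyloxy)-2-[3,4-bis(benzyloxy)phenyl]chroman-4-one | O=C1C[C@H](c2ccc(OCc3ccccc3)c(OCc3ccccc3)c2)Oc2cc(OCc3ccccc3)cc(OCc3ccccc3)c12 | intermediate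
12 | (2R)-5,7-bis(benzyloxy)-2-[3,4-bis(benzyloxy)phenyl]-4-(trimethylsilyloxy)-2H-chromene | C[Si](C)(C)OC1=C[C@H](c2ccc(OCc3ccccc3)c(OCc3ccccc3)c2)Oc2cc(OCc3ccccc3)cc(OCc3ccccc3)c12 | intermediate
13 | (2S,3S)-5,7-bis(benzyloxy)-2-[3,4-bis(benzyloxy)phenyl]-3-bromochroman-4-one (trans) | O=C1[C@@H](Br)[C@H](c2ccc(OCc3ccccc3)c(OCc3ccccc3)c2)Oc2cc(OCc3ccccc3)cc(OCc3ccccc3)c12 | intermediate
14 | (2R,3R)-8-{(2R,3S)-5,7-bis(benzyloxy)-2-[3,4-bis(benzyloxy)phenyl]-4-oxochroman-3-yl}-2-[3,4-bis(benzyloxy)phenyl]-5,7-bis(DBB-oxy)-3-hydroxychroman-4-one | O=C1c2c(OCc5ccc(OCc6ccccc6)c(OCc6ccccc6)c5)cc(OCc5ccc(OCc6ccccc6)c(OCc6ccccc6)c5)c([C@@H]3C(=O)c4c(OCc5ccccc5)cc(OCc5ccccc5)cc4O[C@H]3c3ccc(OCc4ccccc4)c(OCc4ccccc4)c3)c2O[C@H](c2ccc(OCc3ccccc3)c(OCc3ccccc3)c2)[C@H]1O | intermediate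
15 | manniflavanone, (2R,3R)-8-[(2R,3S)-2-(3,4-dihydroxyphenyl)-5,7-dihydroxy-4-oxochroman-3-yl]-2-(3,4-dihydroxyphenyl)-3,5,7-trihydroxychroman-4-one | O=C1c2c(O)cc(O)c([C@@H]3C(=O)c4c(O)cc(O)cc4O[C@H]3c3ccc(O)c(O)c3)c2O[C@H](c2ccc(O)c(O)c2)[C@H]1O | target

## Step count and risks

Total step count: 10. Longest linear sequence: 6 (steps 1, 2, 3, 4, 9, 10 or steps 5, 6, 7, 8, 9, 10).

**Steps most likely to fail**

1. Step 3 (Proposed new method). The ketone oxygen may abstract the hydrogen instead of the aldehyde oxygen, which would close a five-membered benzofuranol ring instead of the chromanone. The excited glyoxal may also decay without reaction, by reversible hydrogen transfer or by electron transfer from the electron-rich benzyl ethers, or lose carbon monoxide by α-cleavage. The fallback uses known chemistry, sets out from 1 and returns to the route at 6. Etherification of 1 with two equivalents of 2 (K2CO3, acetone) should give 1-[2-hydroxy-4,6-bis(DBB-oxy)phenyl]ethanone F1, which MOMCl and i-Pr2NEt should convert into the methoxymethyl ether 1-[2-(methoxymethoxy)-4,6-bis(DBB-oxy)phenyl]ethanone F2. Claisen–Schmidt condensation with 3,4-bis(benzyloxy)benzaldehyde (KOH, EtOH/THF) should give the chalcone (E)-3-[3,4-bis(benzyloxy)phenyl]-1-[2-(methoxymethoxy)-4,6-bis(DBB-oxy)phenyl]prop-2-en-1-one F3. Juliá–Colonna epoxidation (polyleucine of the appropriate handedness, urea–H2O2, DBU, THF) should then give the epoxide [(2R,3S)-3-[3,4-bis(benzyloxy)phenyl]oxiran-2-yl][2-(methoxymethoxy)-4,6-bis(DBB-oxy)phenyl]methanone F4. Dilute HCl in MeOH/THF should remove the methoxymethyl group, and the freed phenol should open the epoxide at the benzylic carbon with inversion. This closes ring C through O1–C2 and returns to the route at 6, already as the single enantiomer, so that step 4 is not needed.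

2. Step 9. The radical may add at C6 instead of C8 of 6, or to ring A of a second molecule of 13. Because the radical is hindered and secondary, addition may also be slow enough that simple reduction of the C–Br bond wins. The fallback sets out from 6 and 11 and returns to the route at 14. Bromination of 6 with NBS (CH2Cl2, −20 °C) should give (2R,3R)-2-[3,4-bis(benzyloxy)phenyl]-5,7-bis(DBB-oxy)-8-bromo-3-hydroxychroman-4-one F5. The silyl enol ether 12, this time isolated from 11, is then coupled with F5 by palladium-catalysed α-arylation of the enol silane (Pd(dba)2, P(t-Bu)3, ZnF2, CsF, DMF, 80 °C). This forms the same C3–C8 bond at a position fixed by the halogen and returns to the route at 14.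

3. Step 4. The acyl-transfer catalyst may discriminate poorly between the enantiomers of so large an alcohol, so that the recovered 6 is not enantiopure. The fallback sets out from 5 and returns to the route at 14. The resolution is left out and racemate 5 is used in step 9 with enantiopure 13, so that unit 1 acts as an internal resolving element. The union should give 14 together with its diastereomer (2S,3S)-8-{(2R,3S)-5,7-bis(benzyloxy)-2-[3,4-bis(benzyloxy)phenyl]-4-oxochroman-3-yl}-2-[3,4-bis(benzyloxy)phenyl]-5,7-bis(DBB-oxy)-3-hydroxychroman-4-one F6. The two are separated by chromatography, and the route continues from 14.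

## Further compounds

F1 | step 3 | 1-[2-hydroxy-4,6-bis(DBB-oxy)phenyl]ethanone | CC(=O)c1c(O)cc(OCc2ccc(OCc3ccccc3)c(OCc3ccccc3)c2)cc1OCc1ccc(OCc2ccccc2)c(OCc2ccccc2)c1
F2 | step 3 | 1-[2-(methoxymethoxy)-4,6-bis(DBB-oxy)phenyl]ethanone | COCOc1cc(OCc2ccc(OCc3ccccc3)c(OCc3ccccc3)c2)cc(OCc2ccc(OCc3ccccc3)c(OCc3ccccc3)c2)c1C(C)=O
F3 | step 3 | (E)-3-[3,4-bis(benzyloxy)phenyl]-1-[2-(methoxymethoxy)-4,6-bis(DBB-oxy)phenyl]prop-2-en-1-one | COCOc1cc(OCc2ccc(OCc3ccccc3)c(OCc3ccccc3)c2)cc(OCc2ccc(OCc3ccccc3)c(OCc3ccccc3)c2)c1C(=O)/C=C/c1ccc(OCc2ccccc2)c(OCc2ccccc2)c1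
F4 | step 3 | [(2R,3S)-3-[3,4-bis(benzyloxy)phenyl]oxiran-2-yl][2-(methoxymethoxy)-4,6-bis(DBB-oxy)phenyl]methanone | COCOc1cc(OCc2ccc(OCc3ccccc3)c(OCc3ccccc3)c2)cc(OCc2ccc(OCc3ccccc3)c(OCc3ccccc3)c2)c1C(=O)[C@@H]1O[C@H]1c1ccc(OCc2ccccc2)c(OCc2ccccc2)c1
F5 | step 9 | (2R,3R)-2-[3,4-bis(benzyloxy)phenyl]-5,7-bis(DBB-oxy)-8-bromo-3-hydroxychroman-4-one | O=C1c2c(OCc3ccc(OCc4ccccc4)c(OCc4ccccc4)c3)cc(OCc3ccc(OCc4ccccc4)c(OCc4ccccc4)c3)c(Br)c2O[C@H](c2ccc(OCc3ccccc3)c(OCc3ccccc3)c2)[C@H]1O
F6 | step 4 | (2S,3S)-8-{(2R,3S)-5,7-bis(benzyloxy)-2-[3,4-bis(benzyloxy)phenyl]-4-oxochroman-3-yl}-2-[3,4-bis(benzyloxy)phenyl]-5,7-bis(DBB-oxy)-3-hydroxychroman-4-one | O=C1c2c(OCc5ccc(OCc6ccccc6)c(OCc6ccccc6)c5)cc(OCc5ccc(OCc6ccccc6)c(OCc6ccccc6)c5)c([C@@H]3C(=O)c4c(OCc5ccccc5)cc(OCc5ccccc5)cc4O[C@H]3c3ccc(OCc4ccccc4)c(OCc4ccccc4)c3)c2O[C@@H](c2ccc(OCc3ccccc3)c(OCc3ccccc3)c2)[C@@H]1O
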